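**Retrosynthetic overview** (spiro[4.5]decane numbering: C1 carbinol, C2 side-chain carbon, C3, C4, C5 spiro atom, C6 C(CH3)OH, C7, C8, C9 enal carbon, C10 hydroxypropyl carbon)
1. Target ⇒ global desilylation, acetylation and i-Bu2AlH unmasking of a Z-α,β-unsaturated nitrile (enal precursor); the triene side chain is attached at C2 by a Mukaiyama-type aldol condensation of a C2 acetaldehyde arm with a dienal acetal made from 6-methylhept-5-en-2-one.
2. The C9 alkylidene comes from a C9 ketone by Horner–Wadsworth–Emmons olefination; the C6 tertiary alcohol comes from a C6=C7 alkene by C1-hydroxyl-directed epoxidation and hydride opening.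
3. Key disconnection: the cyclopentane bonds C4–C5 and C1–C2 are cut together, leading back to a spiro vinyl oxirane on ring A whose oxirane CH carries a 5-silylpent-3-enyl chain (Lewis-acid 1,2-alkyl shift, then Hosomi–Sakurai closure).
4. Enabling feature: the carbinol carbon C1 of the cyclopentane lies between the quaternary spiro atom C5 of the cyclohexane (ring A) and C2, which bears an alkenyl carbon. This is the retron of an α-quaternary aldehyde at C1 and a homoallylic alcohol C1–C2–C=C; C5 is allylic to C6=C7 of ring A in the precursor.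
5. Ring order: ring A is taken from (S)-carvone (C10 side chain by trans alkylation, isopropenyl exchanged for oxygen by Criegee rearrangement, oxirane by a sulfonium ylide); the cyclopentane is formed second, in the key step.

Key step: step 9

Remark: compounds 1, 3, 11, 12, 25, 31 and 34 are taken as purchased; the target in the numbering above is (1S,2S,5S,6S,10R) with a 2E,4E side-chain diene and the formyl group cis to C10. For compounds 5–18 the cyclohexenone numbering of carvone is used (C1 carbonyl carbon, C2 methyl-bearing carbon, C5 oxygen- or isopropenyl-bearing carbon, C6 side-chain carbon).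

**Step 1**
Reactants: 1 3-iodopropan-1-ol
Product: 2 tert-butyl(3-iodopropoxy)diphenylsilane
Conditions: TBDPSCl, imidazole, CH2Cl2, 0 °C to rt
Reagents that add atoms: tert-butyl(chloro)diphenylsilane, CC(C)(C)[Si](Cl)(c1ccccc1)c1ccccc1
Why: Silyl ether formation at the primary alcohol with imidazole as base; no stereocentre is involved.

**Step 2**
Reactants: 3 (S)-(+)-carvone; 2 tert-butyl(3-iodopropoxy)diphenylsilane
Product: 5 (5S,6R)-6-[3-(tert-butyldiphenylsilyloxy)propyl]-2-methyl-5-(prop-1-en-2-yl)cyclohex-2-en-1-one (side chain trans to isopropenyl), via lithium dienolate 4 (not isolated)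
Conditions: LiN(i-Pr)2, THF, −78 °C; then 2, DMPU, −78 to 0 °C
Reagents that add atoms: none
Why: Kinetic α'-deprotonation of the enone and SN2 alkylation of the cross-conjugated lithium enolate (enolate alkylation); the electrophile should enter trans to the adjacent isopropenyl group, which sets C6 (the later C10 of the target).

**Step 3**
Reactants: 5 alkylated carvone
Product: 8 (5S,6R)-5-acetoxy-6-[3-(tert-butyldiphenylsilyloxy)propyl]-2-methylcyclohex-2-en-1-one, via methoxy hydroperoxide 6 (not isolated), via peracetate 7 (not isolated)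
Conditions: O3, CH2Cl2/MeOH, −78 °C; then Ac2O, Et3N, DMAP (cat.), −78 °C to rt
Reagents that add atoms: ozone, [O-][O+]=O; methanol, CO
Why: Ozonolysis of the electron-rich isopropenyl alkene in methanol and Criegee rearrangement of the derived peracetate should replace the isopropenyl group by an acetate with retention at the migrating ring carbon (the acetyl group is the former C–CH3 of the isopropenyl group), while the electron-poor enone alkene should survive.

**Step 4**
Reactants: 8 acetate
Product: 9 (5S,6R)-6-[3-(tert-butyldiphenylsilyloxy)propyl]-5-hydroxy-2-methylcyclohex-2-en-1-one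
Conditions: HCl (cat.), MeOH, 0 °C to rt
Reagents that add atoms: none
Why: Acid-catalysed transesterification removes the acetate without the base that could trigger β-elimination of the β-oxygenated ketone; no stereocentre changes.

**Step 5**
Reactants: 9 hydroxy enone
Product: 10 (5S,6R)-6-[3-(tert-butyldiphenylsilyloxy)propyl]-2-methyl-5-(triethylsilyloxy)cyclohex-2-en-1-one
Conditions: TESCl, imidazole, DMF, 0 °C
Reagents that add atoms: chlorotriethylsilane, CC[Si](Cl)(CC)CC
Why: Silyl ether formation gives a non-participating triethylsilyl ether that can later be removed selectively; no stereocentre changes.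

**Step 6**
Reactants: 11 pent-4-en-1-ol; 12 allyltrimethylsilane
Product: 13 (E)-6-(trimethylsilyl)hex-4-en-1-ol
Conditions: second-generation Grubbs catalyst RuCl2(=CHPh)(PCy3)(H2IMes) (cat.), excess 12, CH2Cl2, 40 °C
Reagents that add atoms: none
Why: Olefin cross-metathesis of a terminal alkene with excess allylsilane should give mainly the E-allylsilane; its alkene geometry is not carried into the target.

**Step 7**
Reactants: 13 (E)-6-(trimethylsilyl)hex-4-en-1-ol
Product: 15 [(E)-6-(trimethylsilyl)hex-4-en-1-yl]diphenylsulfonium trifluoromethanesulfonate, via alkyl triflate 14 (not isolated)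
Conditions: Tf2O, 2,6-lutidine, CH2Cl2, −78 °C; then Ph2S, −78 °C to rt
Reagents that add atoms: trifluoromethanesulfonic anhydride, O=S(=O)(OS(=O)(=O)C(F)(F)F)C(F)(F)F; diphenyl sulfide, c1ccc(Sc2ccccc2)cc1
Why: O-triflation of the primary alcohol and SN2 alkylation of diphenyl sulfide by the triflate give the sulfonium salt, the hindered base keeping the allylsilane away from acid.

**Step 8**
Reactants: 15 sulfonium triflate; 10 silyloxy enone
Product: 17 spiro vinyl oxirane (oxirane on the former C1 of 10, oxygen cis to the C6 side chain, oxirane CH bearing the (E)-5-(trimethylsilyl)pent-3-enyl chain as a mixture of epimers), via sulfonium ylide 16 (not isolated)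
Conditions: LiN(i-Pr)2, THF, −78 °C; then 10, −78 to −20 °C
Reagents that add atoms: none
Why: Corey–Chaykovsky epoxidation with an unstabilised sulfonium alkylide (1,2-addition to the enone carbonyl, then ring closure); the bulky ylide should approach anti to the neighbouring C6 side chain, and the oxirane CH epimers converge in step 9.

**Step 9**
Reactants: 17 spiro vinyl oxirane
Product: 19 2-ethenyl-6-methyl-10-[3-(tert-butyldiphenylsilyloxy)propyl]-9-(triethylsilyloxy)spiro[4.5]dec-6-en-1-ol (C1–OH on the cyclopentane face turned to C6 and trans to the C2 vinyl group; C4 trans and C1 cis to the C10 side chain), via aldehyde 18 (not isolated)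
Conditions: MeAl(OC6H2-2,6-t-Bu2-4-Br)2 (2.5 equiv), CH2Cl2, −78 to 0 °C; aq. NaHCO3
Reagents that add atoms: none
Why: Proposed new method: the bulky aluminium aryloxide ionises the vinyl oxirane at its allylic, fully substituted carbon (the later spiro C5), the chain carbon C4 then shifts from the oxirane CH to C5 (Meinwald-type 1,2-alkyl shift) to give the α-quaternary aldehyde 18 still bound to aluminium, and the tethered allylsilane adds to this activated aldehyde with loss of the silyl group (Hosomi–Sakurai allylation), so that the C4–C5 and C1–C2 bonds form in one flask. The closest known reaction types are the rearrangement of trisubstituted epoxides to aldehydes with this same reagent, in which its bulk steers alkyl over hydride migration, and the tandem epoxide rearrangement–allylsilane addition known between two molecules. Only the cyclopentane closes, by 5-exo-trig attack of the allylsilane γ-carbon (C2) on the aldehyde carbon C1. C5 is controlled by the C10 stereocentre: allylic 1,3-strain with the in-plane exocyclic carbon turns the C10 side chain pseudo-axial in the cyclohexenyl cation, so C4 should migrate to the opposite face (also anti to the departing oxygen), leaving the formyl carbon cis to that chain. C1 and C2 are controlled by the new quaternary centre and the aluminium group: the metal-bound oxygen should point to the flat C6=C7 side and away from the branched C10, and an open antiperiplanar transition state should place the vinyl group trans to it. The step needs alkyl over hydride migration and ring closure faster than proton loss from the cation, which the bulk of the Lewis acid, the absence of α-hydrogens in 18 and the short tether should secure.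

**Step 10**
Reactants: 19 spiro homoallylic alcohol
Product: 20 6,7-epoxide of 19 (epoxide oxygen on the ring A face that carries C1)
Conditions: VO(acac)2 (cat.), t-BuOOH, CH2Cl2, 0 °C to rt
Reagents that add atoms: tert-butyl hydroperoxide, CC(C)(C)OO
Why: Hydroxyl-directed epoxidation of the homoallylic alcohol; vanadium bound to the C1 oxygen should deliver oxygen to the C6=C7 face that carries C1 and leave the less electron-rich vinyl group untouched, which sets the configuration of C6.

**Step 11**
Reactants: 20 epoxy alcohol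
Product: 21 2-ethenyl-6-methyl-10-[3-(tert-butyldiphenylsilyloxy)propyl]-9-(triethylsilyloxy)spiro[4.5]decane-1,6-diol (C6–OH cis to C1 on ring A)
Conditions: LiEt3BH, THF, 0 °C to rt; H2O
Reagents that add atoms: none
Why: SN2 hydride opening of the trisubstituted epoxide at its less substituted carbon C7 (trans-diaxial opening) should leave the tertiary C6 alcohol with the configuration set in step 10.

**Step 12**
Reactants: 21 diol
Product: 22 1,6-O-(di-tert-butylsilylene) derivative of 21
Conditions: t-Bu2Si(OTf)2, 2,6-lutidine, CH2Cl2, 0 °C to rt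
Reagents that add atoms: di-tert-butylsilyl bis(trifluoromethanesulfonate), CC(C)(C)[Si](OS(=O)(=O)C(F)(F)F)(OS(=O)(=O)C(F)(F)F)C(C)(C)C
Why: Cyclic silylene formation across the 1,3-diol (C1–OH and C6–OH on the same side) protects both hydroxyls in a six-membered ring; no stereocentre changes.

**Step 13**
Reactants: 22 silylene
Product: 23 C9 alcohol (triethylsilyl group removed)
Conditions: PPTS, MeOH/CH2Cl2, 0 °C to rt
Reagents that add atoms: none
Why: Mild acidic methanolysis cleaves the triethylsilyl ether selectively, the di-tert-butylsilylene and tert-butyldiphenylsilyl groups being far more stable to acid.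

**Step 14**
Reactants: 23 C9 alcohol
Product: 24 C9 ketone
Conditions: Dess–Martin periodinane, NaHCO3, CH2Cl2, rt
Reagents that add atoms: none
Why: Dess–Martin oxidation of the secondary alcohol under buffered, non-epimerising conditions gives the ketone.

**Step 15**
Reactants: 24 C9 ketone; 25 diethyl (1-cyanoethyl)phosphonate
Product: 26 (Z)-2-(spirocycle-9-ylidene)propanenitrile (nitrile cis to C10, methyl cis to C8)
Conditions: NaH, DME, 0 to 65 °C
Reagents that add atoms: none
Why: Horner–Wadsworth–Emmons olefination with a small cyano phosphonate should tolerate the hindered ketone and place the slim nitrile cis to the branched C10 and the methyl group cis to C8, giving the Z nitrile (masked Z enal) without touching the C10 methine.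

**Step 16**
Reactants: 26 nitrile
Product: 28 2-(2-hydroxyethyl) compound, via B-alkyl-9-borabicyclononane 27 (not isolated)
Conditions: 9-BBN, THF, 0 °C to rt; then H2O2, aq. NaOAc, 0 °C
Reagents that add atoms: hydrogen peroxide, OO
Why: Anti-Markovnikov hydroboration of the only reactive (monosubstituted) alkene and buffered peroxide oxidation, mild enough to spare the conjugated nitrile, should give the primary alcohol.

**Step 17**
Reactants: 28 primary alcohol
Product: 29 2-(2-oxoethyl) aldehyde
Conditions: Dess–Martin periodinane, NaHCO3, CH2Cl2, rt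
Reagents that add atoms: none
Why: Dess–Martin oxidation of the primary alcohol to the aldehyde.

**Step 18**
Reactants: 29 aldehyde
Product: 30 trimethylsilyl enol ether of 29 (mixture of enol ether isomers)
Conditions: TMSOTf, Et3N, CH2Cl2, −20 °C to rt
Reagents that add atoms: trimethylsilyl trifluoromethanesulfonate, C[Si](C)(C)OS(=O)(=O)C(F)(F)F
Why: Soft enolisation (silyl triflate and amine) converts the aldehyde into its enol silane without a strong base, which would deprotonate γ to the nitrile; the enol ether geometry is irrelevant.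

**Step 19**
Reactants: 31 6-methylhept-5-en-2-one
Product: 33 6-methylhepta-1,5-dien-2-yl trifluoromethanesulfonate, via lithium enolate 32 (not isolated)
Conditions: LiN(i-Pr)2, THF, −78 °C; then PhNTf2, −78 °C to rt
Reagents that add atoms: N-phenylbis(trifluoromethanesulfonimide), O=S(=O)(N(c1ccccc1)S(=O)(=O)C(F)(F)F)C(F)(F)F
Why: Kinetic deprotonation at the methyl group of the methyl ketone and O-sulfonylation of the enolate give the 1,1-disubstituted enol triflate.

**Step 20**
Reactants: 33 enol triflate; 34 acrolein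
Product: 35 (2E)-8-methyl-4-methylidenenona-2,7-dienal
Conditions: Pd(OAc)2 (cat.), Et3N, DMF, rt to 50 °C
Reagents that add atoms: none
Why: Heck reaction of the alkenyl triflate with acrolein (syn carbopalladation, syn β-hydride elimination) should give the E-configured dienal.

**Step 21**
Reactants: 35 dienal
Product: 36 (2E)-1,1-dimethoxy-8-methyl-4-methylidenenona-2,7-diene
Conditions: HC(OMe)3, PPTS (cat.), rt
Reagents that add atoms: trimethyl orthoformate, COC(OC)OC
Why: Acid-catalysed acetalisation with the orthoformate as methanol source and dehydrating agent.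

**Step 22**
Reactants: 30 enol silane; 36 dienal dimethyl acetal
Product: 38 (2E,4E)-trienal (formyl group on the carbon attached to C2, side chain complete), via β-methoxy aldehyde 37 (not isolated)
Conditions: TMSOTf (cat.), CH2Cl2, −78 °C; then DBU, −78 °C to rt
Reagents that add atoms: none
Why: Mukaiyama-type addition of the enol silane to the oxocarbenium ion of the unsaturated acetal (attack at the acetal carbon), followed by base-induced E1cB loss of methanol, is an aldol condensation without strong base and should give the thermodynamically preferred 2E-enal with the formyl group trans to the diene.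

**Step 23**
Reactants: 38 trienal nitrile
Product: 40 hydroxy enal (side-chain CH2OH, ring A Z-enal), via aluminated aldimine 39 (not isolated)
Conditions: i-Bu2AlH, CH2Cl2, −78 to −40 °C; then aq. potassium sodium tartrate, wet SiO2
Reagents that add atoms: water, O
Why: Hydride reduction converts the trienal into the allylic alcohol and the hindered nitrile into an N-aluminated aldimine, which is hydrolysed on work-up to the ring A enal with retention of the alkene geometry.

**Step 24**
Reactants: 40 hydroxy enal
Product: 41 allylic acetate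
Conditions: Ac2O, pyridine, DMAP (cat.), CH2Cl2, 0 °C
Reagents that add atoms: acetic anhydride, CC(=O)OC(C)=O
Why: Acylation of the only free hydroxyl group, the primary allylic alcohol.

**Step 25**
Reactants: 41 fully protected acetate
Product: 42 target, [(2E,4E)-2-[(1S,2S,5S,6S,10R)-1,6-dihydroxy-10-(3-hydroxypropyl)-6-methyl-9-[(Z)-1-oxopropan-2-ylidene]spiro[4.5]decan-2-yl]-10-methyl-6-methylideneundeca-2,4,9-trien-1-yl] acetate
Conditions: HF·pyridine, pyridine, THF, 0 °C to rt
Reagents that add atoms: none
Why: Fluoride-mediated cleavage of the tert-butyldiphenylsilyl ether and the di-tert-butylsilylene under buffered conditions that should spare the allylic acetate, the enal and the triene, with all stereocentres untouched.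

**Compound list**
1 | 3-iodopropan-1-ol | OCCCI | starting material
2 | tert-butyl(3-iodopropoxy)diphenylsilane | ICCCO[Si](c1ccccc1)(c1ccccc1)C(C)(C)C | intermediate
3 | (S)-(+)-carvone | CC1=CC[C@@H](CC1=O)C(C)=C | starting material
4 | lithium dienolate of carvone (kinetic, at C6) | [Li+].[O-]C1=C[C@@H](C(C)=C)CC=C1C | intermediate
5 | (5S,6R)-6-[3-(tert-butyldiphenylsilyloxy)propyl]-2-methyl-5-(prop-1-en-2-yl)cyclohex-2-en-1-one | O=C1C(C)=CC[C@H](C(C)=C)[C@H]1CCCO[Si](c2ccccc2)(c2ccccc2)C(C)(C)C | intermediate
6 | α-methoxy hydroperoxide from ozonolysis of 5 (new centre unassigned) | O=C1C(C)=CC[C@H](C(C)(OC)OO)[C@H]1CCCO[Si](c2ccccc2)(c2ccccc2)C(C)(C)C | intermediate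
7 | peracetate of 6 | O=C1C(C)=CC[C@H](C(C)(OC)OOC(C)=O)[C@H]1CCCO[Si](c2ccccc2)(c2ccccc2)C(C)(C)C | intermediate
8 | (5S,6R)-5-acetoxy-6-[3-(tert-butyldiphenylsilyloxy)propyl]-2-methylcyclohex-2-en-1-one | O=C1C(C)=CC[C@H](OC(C)=O)[C@H]1CCCO[Si](c2ccccc2)(c2ccccc2)C(C)(C)C | intermediate
9 | (5S,6R)-6-[3-(tert-butyldiphenylsilyloxy)propyl]-5-hydroxy-2-methylcyclohex-2-en-1-one | O=C1C(C)=CC[C@H](O)[C@H]1CCCO[Si](c2ccccc2)(c2ccccc2)C(C)(C)C | intermediate
10 | (5S,6R)-6-[3-(tert-butyldiphenylsilyloxy)propyl]-2-methyl-5-(triethylsilyloxy)cyclohex-2-en-1-one | O=C1C(C)=CC[C@H](O[Si](CC)(CC)CC)[C@H]1CCCO[Si](c2ccccc2)(c2ccccc2)C(C)(C)C | intermediate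
11 | pent-4-en-1-ol | OCCCC=C | starting material
12 | allyltrimethylsilane | C=CC[Si](C)(C)C | starting material
13 | (E)-6-(trimethylsilyl)hex-4-en-1-ol | OCCC/C=C/C[Si](C)(C)C | intermediate
14 | (E)-6-(trimethylsilyl)hex-4-en-1-yl trifluoromethanesulfonate | C[Si](C)(C)C/C=C/CCCOS(=O)(=O)C(F)(F)F | intermediate
15 | [(E)-6-(trimethylsilyl)hex-4-en-1-yl]diphenylsulfonium trifluoromethanesulfonate | C[Si](C)(C)C/C=C/CCC[S+](c1ccccc1)c1ccccc1.[O-]S(=O)(=O)C(F)(F)F | intermediate
16 | diphenylsulfonium (E)-6-(trimethylsilyl)hex-4-en-1-ylide | C[Si](C)(C)C/C=C/CC[CH-][S+](c1ccccc1)c1ccccc1 | intermediate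
17 | spiro vinyl oxirane (oxygen cis to the C6 side chain; oxirane CH unassigned) | C[Si](C)(C)C/C=C/CCC1O[C@]12C(C)=CC[C@H](O[Si](CC)(CC)CC)[C@H]2CCCO[Si](c3ccccc3)(c3ccccc3)C(C)(C)C | intermediate
18 | 2-methyl-1-[(E)-5-(trimethylsilyl)pent-3-en-1-yl]-6-[3-(tert-butyldiphenylsilyloxy)propyl]-5-(triethylsilyloxy)cyclohex-2-ene-1-carbaldehyde (formyl cis to the C6 side chain) | C[Si](C)(C)C/C=C/CC[C@]1(C=O)C(C)=CC[C@H](O[Si](CC)(CC)CC)[C@H]1CCCO[Si](c2ccccc2)(c2ccccc2)C(C)(C)C | intermediate
19 | 2-ethenyl-6-methyl-10-[3-(tert-butyldiphenylsilyloxy)propyl]-9-(triethylsilyloxy)spiro[4.5]dec-6-en-1-ol | C=C[C@@H]1CC[C@]2([C@H](CCCO[Si](c3ccccc3)(c3ccccc3)C(C)(C)C)[C@@H](O[Si](CC)(CC)CC)CC=C2C)[C@H]1O | intermediate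
20 | 6,7-epoxide of 19 | C=C[C@@H]1CC[C@]2([C@H](CCCO[Si](c4ccccc4)(c4ccccc4)C(C)(C)C)[C@@H](O[Si](CC)(CC)CC)C[C@@H]3O[C@]23C)[C@H]1O | intermediate
21 | spiro[4.5]decane-1,6-diol (vinyl at C2, triethylsilyloxy at C9) | C=C[C@@H]1CC[C@]2([C@H](CCCO[Si](c3ccccc3)(c3ccccc3)C(C)(C)C)[C@@H](O[Si](CC)(CC)CC)CC[C@]2(C)O)[C@H]1O | intermediate
22 | 1,6-O-(di-tert-butylsilylene) derivative of 21 | C=C[C@@H]1CC[C@]2([C@H](CCCO[Si](c4ccccc4)(c4ccccc4)C(C)(C)C)[C@@H](O[Si](CC)(CC)CC)CC[C@]2(C)O3)[C@H]1O[Si]3(C(C)(C)C)C(C)(C)C | intermediate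
23 | C9 alcohol | C=C[C@@H]1CC[C@]2([C@H](CCCO[Si](c4ccccc4)(c4ccccc4)C(C)(C)C)[C@@H](O)CC[C@]2(C)O3)[C@H]1O[Si]3(C(C)(C)C)C(C)(C)C | intermediate
24 | C9 ketone | C=C[C@@H]1CC[C@]2([C@H](CCCO[Si](c4ccccc4)(c4ccccc4)C(C)(C)C)C(=O)CC[C@]2(C)O3)[C@H]1O[Si]3(C(C)(C)C)C(C)(C)C | intermediate
25 | diethyl (1-cyanoethyl)phosphonate | CCOP(=O)(OCC)C(C)C#N | starting material
26 | (Z)-α,β-unsaturated nitrile at C9 | C=C[C@@H]1CC[C@]2([C@H](CCCO[Si](c4ccccc4)(c4ccccc4)C(C)(C)C)/C(=C(/C)C#N)CC[C@]2(C)O3)[C@H]1O[Si]3(C(C)(C)C)C(C)(C)C | intermediate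
27 | B-alkyl-9-borabicyclo[3.3.1]nonane from 26 | C1CCC2CCCC1B2CC[C@@H]3CC[C@]4([C@H](CCCO[Si](c5ccccc5)(c5ccccc5)C(C)(C)C)/C(=C(/C)C#N)CC[C@]4(C)O6)[C@H]3O[Si]6(C(C)(C)C)C(C)(C)C | intermediate
28 | 2-(2-hydroxyethyl) nitrile | OCC[C@@H]1CC[C@]2([C@H](CCCO[Si](c4ccccc4)(c4ccccc4)C(C)(C)C)/C(=C(/C)C#N)CC[C@]2(C)O3)[C@H]1O[Si]3(C(C)(C)C)C(C)(C)C | intermediate
29 | 2-(2-oxoethyl) nitrile (aldehyde) | O=CC[C@@H]1CC[C@]2([C@H](CCCO[Si](c4ccccc4)(c4ccccc4)C(C)(C)C)/C(=C(/C)C#N)CC[C@]2(C)O3)[C@H]1O[Si]3(C(C)(C)C)C(C)(C)C | intermediate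
30 | trimethylsilyl enol ether of 29 (enol geometry unassigned) | C[Si](C)(C)OC=C[C@@H]1CC[C@]2([C@H](CCCO[Si](c4ccccc4)(c4ccccc4)C(C)(C)C)/C(=C(/C)C#N)CC[C@]2(C)O3)[C@H]1O[Si]3(C(C)(C)C)C(C)(C)C | intermediate
31 | 6-methylhept-5-en-2-one | CC(=O)CCC=C(C)C | starting material
32 | lithium enolate of 31 (kinetic, terminal) | [Li+].[O-]C(=C)CCC=C(C)C | intermediate
33 | 6-methylhepta-1,5-dien-2-yl trifluoromethanesulfonate | C=C(OS(=O)(=O)C(F)(F)F)CCC=C(C)C | intermediate
34 | acrolein | C=CC=O | starting material
35 | (2E)-8-methyl-4-methylidenenona-2,7-dienal | O=C/C=C/C(=C)CCC=C(C)C | intermediate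
36 | (2E)-1,1-dimethoxy-8-methyl-4-methylidenenona-2,7-diene | COC(OC)/C=C/C(=C)CCC=C(C)C | intermediate
37 | β-methoxy aldehyde adduct (two new centres unassigned) | C=C(/C=C/C(OC)C(C=O)[C@@H]1CC[C@]2([C@H](CCCO[Si](c4ccccc4)(c4ccccc4)C(C)(C)C)/C(=C(/C)C#N)CC[C@]2(C)O3)[C@H]1O[Si]3(C(C)(C)C)C(C)(C)C)CCC=C(C)C | intermediate
38 | (2E,4E)-trienal nitrile | C=C(/C=C/C=C(/C=O)[C@@H]1CC[C@]2([C@H](CCCO[Si](c4ccccc4)(c4ccccc4)C(C)(C)C)/C(=C(/C)C#N)CC[C@]2(C)O3)[C@H]1O[Si]3(C(C)(C)C)C(C)(C)C)CCC=C(C)C | intermediate
39 | O-aluminated allylic alkoxide / N-aluminated aldimine | C=C(/C=C/C=C(/CO[Al](CC(C)C)CC(C)C)[C@@H]1CC[C@]2([C@H](CCCO[Si](c4ccccc4)(c4ccccc4)C(C)(C)C)/C(=C(/C)C=N[Al](CC(C)C)CC(C)C)CC[C@]2(C)O3)[C@H]1O[Si]3(C(C)(C)C)C(C)(C)C)CCC=C(C)C | intermediate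
40 | hydroxy enal (side-chain CH2OH, ring A Z-enal) | C=C(/C=C/C=C(/CO)[C@@H]1CC[C@]2([C@H](CCCO[Si](c4ccccc4)(c4ccccc4)C(C)(C)C)/C(=C(/C)C=O)CC[C@]2(C)O3)[C@H]1O[Si]3(C(C)(C)C)C(C)(C)C)CCC=C(C)C | intermediate
41 | protected target (allylic acetate, silylene, silyl ether) | C=C(/C=C/C=C(/COC(C)=O)[C@@H]1CC[C@]2([C@H](CCCO[Si](c4ccccc4)(c4ccccc4)C(C)(C)C)/C(=C(/C)C=O)CC[C@]2(C)O3)[C@H]1O[Si]3(C(C)(C)C)C(C)(C)C)CCC=C(C)C | intermediate
42 | CNP0204268.2 | C=C(/C=C/C=C(/COC(C)=O)[C@@H]1CC[C@]2([C@H](CCCO)/C(=C(/C)C=O)CC[C@]2(C)O)[C@H]1O)CCC=C(C)C | target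

**Step count**
Total: 25 steps. Longest linear sequence: 20 steps from 3-iodopropan-1-ol 1 (steps 1–5, 8–18, 22–25).

**Steps most likely to fail**

1. Step 9 (key step, proposed new method). Hydride instead of alkyl migration, or proton loss from the allylic cation, may divert the rearrangement; the hindered aluminium-bound aldehyde may fail to cyclise; or facial control at C5, C1 and C2 may erode. Fallback by known chemistry, setting out from ketone 10 and coming back at aldehyde 18 (isolated here) and then 19: Wittig methoxymethylenation of 10 with Ph3P=CHOMe should give the dienyl methyl ether F1, and mild acid hydrolysis (oxalic acid on wet silica) the conjugated aldehyde F2. Its potassium dienolate (KOt-Bu, THF) should be alkylated at the α-carbon, anti to the neighbouring side chain, by (E)-(5-iodopent-2-en-1-yl)trimethylsilane F4 to give 18. F4 would be made from (E)-5-(trimethylsilyl)pent-3-en-1-ol F3 (cross-metathesis of but-3-en-1-ol with 12, then I2, PPh3, imidazole). A separate SnCl4-promoted Hosomi–Sakurai cyclisation of 18 at −78 °C should then give 19.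

2. Step 8. The basic ylide may enolise the hindered, α'-branched enone instead of adding to its carbonyl group, so that conversion stays low. Fallback from alcohol 13 and ketone 10, coming back at 17: Dess–Martin oxidation of 13 should give (E)-6-(trimethylsilyl)hex-4-enal F5, and PhSeH with ZnCl2 the bis(phenylseleno)acetal F6. Selenium–lithium exchange with n-BuLi gives an α-seleno alkyllithium, a class of reagent that adds to hindered and enolisable ketones; with 10 it should give the β-hydroxy selenide F7. Methylation at selenium (MeI, AgBF4) and treatment with KOt-Bu should close the oxirane 17.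

3. Step 15. The olefination of the hindered ketone may be slow, with base-induced epimerisation of the adjacent C10 methine and incomplete control of the alkene geometry. Fallback from ketone 24, coming back at nitrile 26: addition of CH2=C(CH3)MgBr with CeCl3 should give the tertiary allylic alcohol F8. Oxidative 1,3-transposition with pyridinium chlorochromate, [C5H5NH][CrO3Cl] (Babler–Dauben oxidation), should give the tetrasubstituted Z-enal F9, which can be equilibrated to the less strained isomer. Iodine in aqueous ammonia/THF should convert the aldehyde into nitrile 26.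

**Further compounds**
F1 | step 9 | dienyl methyl ether from 10 (enol ether geometry unassigned) | COC=C1C(C)=CC[C@H](O[Si](CC)(CC)CC)[C@H]1CCCO[Si](c2ccccc2)(c2ccccc2)C(C)(C)C
F2 | step 9 | 2-methyl-6-[3-(tert-butyldiphenylsilyloxy)propyl]-5-(triethylsilyloxy)cyclohex-1-ene-1-carbaldehyde | O=CC1=C(C)CC[C@H](O[Si](CC)(CC)CC)[C@H]1CCCO[Si](c2ccccc2)(c2ccccc2)C(C)(C)C
F3 | step 9 | (E)-5-(trimethylsilyl)pent-3-en-1-ol | OCC/C=C/C[Si](C)(C)C
F4 | step 9 | (E)-(5-iodopent-2-en-1-yl)trimethylsilane | ICC/C=C/C[Si](C)(C)C
F5 | step 8 | (E)-6-(trimethylsilyl)hex-4-enal | O=CCC/C=C/C[Si](C)(C)C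
F6 | step 8 | (E)-[6,6-bis(phenylselanyl)hex-2-en-1-yl]trimethylsilane | C[Si](C)(C)C/C=C/CCC([Se]c1ccccc1)[Se]c1ccccc1
F7 | step 8 | β-hydroxy selenide from 10 (selenide-bearing carbon unassigned) | C[Si](C)(C)C/C=C/CCC([Se]c1ccccc1)[C@]2(O)C(C)=CC[C@H](O[Si](CC)(CC)CC)[C@H]2CCCO[Si](c3ccccc3)(c3ccccc3)C(C)(C)C
F8 | step 15 | tertiary allylic alcohol from 24 (carbinol centre unassigned) | C=C[C@@H]1CC[C@]2([C@H](CCCO[Si](c4ccccc4)(c4ccccc4)C(C)(C)C)C(O)(C(C)=C)CC[C@]2(C)O3)[C@H]1O[Si]3(C(C)(C)C)C(C)(C)C
F9 | step 15 | tetrasubstituted Z-enal at C9 | C=C[C@@H]1CC[C@]2([C@H](CCCO[Si](c4ccccc4)(c4ccccc4)C(C)(C)C)/C(=C(/C)C=O)CC[C@]2(C)O3)[C@H]1O[Si]3(C(C)(C)C)C(C)(C)C
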